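**Plan**

- Retrosynthesis: after removal of four silyl ethers, ring C is cut at C4–C3 and at O1–C2 (retro-hetero-Diels–Alder) into an ortho-quinone methide of ring A and a protected 4-vinylphenol. The methide carbon is then traced back to a Mannich CH2–N arm, the diketone to a benzyl ketone (C–H oxidation), and the aryl–acyl bond to phloroglucinol is cut last.
- Forward: ring A is bought as phloroglucinol and acylated. Three phenols are silylated so that only the ketone-chelated one stays free. CH2 → C=O gives the 1,2-diketone, a CH2NMe2 arm is placed ortho to the free phenol, ring C is closed last by the cycloaddition, and desilylation ends the route.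
- Enabling feature: the single free oxygen of ring A (the later O1) lies between the aminomethyl carbon (the later C4) and the C8 ketone. It alone can become the quinone-methide oxygen, which gives the 8-acyl and not the 6-acyl flavan. With the C8 carbonyl oxygen it forms a 1,3-dioxygen chelate that holds a chiral copper Lewis acid on the heterodiene O1=C8a–C4a=C4.
- Stereochemistry: C2 is the only stereocenter. It is set in the cycloaddition by the bis(oxazoline) ligand on copper and is not touched afterwards.

Key step: step 6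

Assumption: the ortho-hydroxyaryl 1,2-diketones of the route and the target are written as open diketones; their cyclic hemiketal tautomers (2-aryl-2-hydroxybenzofuran-3-ones) are taken to be in mobile equilibrium with them. TBS = tert-butyldimethylsilyl.

**Route**

Step 1
Reactants: 1 phloroglucinol (benzene-1,3,5-triol); 2 4-hydroxyphenylacetic acid
Product: 3 2-(4-hydroxyphenyl)-1-(2,4,6-trihydroxyphenyl)ethan-1-one
Conditions: BF3·OEt2 (as solvent), 85 °C; then aq. NaOAc
Reagents that add atoms: none
Why: Friedel–Crafts C-acylation (Houben–Hoesch type) of the symmetric, highly nucleophilic triol by the BF3-activated acid, which should stop after one acylation because the product is held as a deactivated boron chelate.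

Step 2
Reactants: 3 2-(4-hydroxyphenyl)-1-(2,4,6-trihydroxyphenyl)ethan-1-one
Product: 4 1-[2,4-bis(TBS-oxy)-6-hydroxyphenyl]-2-[4-(TBS-oxy)phenyl]ethan-1-one
Conditions: TBSCl (3.2 equiv), imidazole (6.5 equiv), DMF, 0 °C → rt
Reagents that add atoms: tert-butyldimethylsilyl chloride (TBSCl), CC(C)(C)[Si](C)(C)Cl
Why: Silyl ether formation at the 4'-OH, the para-OH and one of the two equivalent ortho-OH groups, after which the remaining ortho-OH is locked in a hydrogen bond to the ketone and should stay free as the later ring oxygen O1.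

Step 3
Reactants: 4 1-[2,4-bis(TBS-oxy)-6-hydroxyphenyl]-2-[4-(TBS-oxy)phenyl]ethan-1-one
Product: 5 1-[2,4-bis(TBS-oxy)-6-hydroxyphenyl]-2-[4-(TBS-oxy)phenyl]ethane-1,2-dione
Conditions: SeO2 (1.5 equiv), 1,4-dioxane, 95 °C
Reagents that add atoms: selenium dioxide, O=[Se]=O
Why: Riley oxidation of the doubly activated methylene between the ketone and the aryl ring, through its enol, to the 1,2-diketone; the molecule has no other enolisable or allylic C–H, and the aryl silyl ethers should tolerate the neutral, water-poor medium.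

Step 4
Reactants: 5 1-[2,4-bis(TBS-oxy)-6-hydroxyphenyl]-2-[4-(TBS-oxy)phenyl]ethane-1,2-dione
Product: 6 1-[4,6-bis(TBS-oxy)-3-[(dimethylamino)methyl]-2-hydroxyphenyl]-2-[4-(TBS-oxy)phenyl]ethane-1,2-dione
Conditions: Me2N=CH2+ I− (1.3 equiv), iPr2NEt (1.3 equiv), CH2Cl2, 0 °C → rt
Reagents that add atoms: N,N-dimethylmethyleneiminium iodide, C=[N+](C)C.[I-]
Why: Phenol Mannich reaction in which the phenoxide attacks the preformed iminium ion through its only free ortho carbon, the other ring C–H being para and shut in between two bulky silyloxy groups, while the non-enolisable diketone cannot undergo a ketone Mannich reaction.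

Step 5
Reactants: 6 1-[4,6-bis(TBS-oxy)-3-[(dimethylamino)methyl]-2-hydroxyphenyl]-2-[4-(TBS-oxy)phenyl]ethane-1,2-dione
Product: 7 [4,6-bis(TBS-oxy)-2-hydroxy-3-[2-[4-(TBS-oxy)phenyl]-2-oxoacetyl]phenyl]methyl-trimethylammonium trifluoromethanesulfonate
Conditions: MeOTf (1.05 equiv), CH2Cl2, −20 °C → 0 °C; solvent removed cold, salt used at once
Reagents that add atoms: methyl trifluoromethanesulfonate (MeOTf), COS(=O)(=O)C(F)(F)F
Why: Menshutkin N-methylation, the tertiary amine being far more nucleophilic than the hydrogen-bonded phenol; the NMe3+ group is the nucleofuge that should let the quinone methide form below room temperature.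

Step 6
Reactants: 7 [4,6-bis(TBS-oxy)-2-hydroxy-3-[2-[4-(TBS-oxy)phenyl]-2-oxoacetyl]phenyl]methyl-trimethylammonium trifluoromethanesulfonate; 8 tert-butyldimethyl(4-vinylphenoxy)silane
Product: 10 1-[(2S)-5,7-bis(TBS-oxy)-2-[4-(TBS-oxy)phenyl]-3,4-dihydro-2H-chromen-8-yl]-2-[4-(TBS-oxy)phenyl]ethane-1,2-dione, via copper-bound ortho-quinone methide 9 (not isolated)
Conditions: Cu(OTf)2 (10 mol %), 2,2'-isopropylidenebis(4-tert-butyl-2-oxazoline) (11 mol %; whichever enantiomer delivers 10), 2,6-di-tert-butylpyridine (20 mol %), 8 (3 equiv), 4 Å MS, CH2Cl2, −40 → −10 °C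
Reagents that add atoms: none
Why: Proposed new method: the phenol oxygen and the neighbouring ring-A ketone oxygen of 7 should bind the divalent copper of the Cu(OTf)2–bis(oxazoline) catalyst as a six-membered chelate, the acidified phenol passes its proton to the hindered pyridine shuttle and Me3N leaves (E1cB), so that ortho-quinone methide 9 is formed on the metal and the amine ends as its triflate salt. The bound, cationic heterodiene (O=C–C=CH2 of ring A) should then take up the electron-rich styrene 8 in an inverse-electron-demand hetero-Diels–Alder reaction that is concerted but asynchronous, the C–C bond from the methide carbon to the styrene terminus leading and the O–C(benzylic) bond following. The closest known reaction types are the thermal or Lewis-acid cycloaddition of ortho-quinone methides from quaternised Mannich bases with styrenes, which gives racemic flavans, and the enantioselective hetero-Diels–Alder reaction of two-point-bound α,β-unsaturated carbonyl heterodienes with electron-rich alkenes under bis(oxazoline) complexes of Cu(OTf)2; new is their union on a methide-unsubstituted quinone methide whose own acyl group is the second binding point. Ring C closes in the [4+2] mode (in the stepwise limit a 6-exo-trig capture of the para-silyloxybenzyl cation by the copper-bound oxygen), and ring A regains its aromaticity. The only new stereocenter, C2, is controlled by the ligand, whose tert-butyl groups screen one face of the planar chelate so that the styrene adds to the open face with its aryl group endo; the ligand enantiomer that furnishes (2S) is the one taken, and the sense is to be confirmed on the first run. The step needs head-to-tail orientation, which the polarisation of both partners secures; it needs the right phenol oxygen, which is secured because only one hydroxyl is free; and it needs a silent racemic background and no styrene oligomerisation, for which the salt 7 should not ionise off the metal at low temperature and the hindered pyridine traps stray protons.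

Step 7
Reactants: 10 1-[(2S)-5,7-bis(TBS-oxy)-2-[4-(TBS-oxy)phenyl]-3,4-dihydro-2H-chromen-8-yl]-2-[4-(TBS-oxy)phenyl]ethane-1,2-dione
Product: 11 1-[(2S)-5,7-dihydroxy-2-(4-hydroxyphenyl)-3,4-dihydro-2H-chromen-8-yl]-2-(4-hydroxyphenyl)ethane-1,2-dione (CNP0332855.1)
Conditions: Bu4NF (4.4 equiv), AcOH (4.4 equiv), THF, 0 °C, argon
Reagents that add atoms: none
Why: Fluoride-induced cleavage of the four aryl O–Si bonds (strong Si–F bond) with acetic acid protonating each phenoxide as it forms, so that neither a benzilic acid rearrangement of the diketone nor a base-induced opening of ring C at C2 should occur and the (2S) center is kept.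

**Compound list**

1 | phloroglucinol (benzene-1,3,5-triol) | Oc1cc(O)cc(O)c1 | starting material
2 | 4-hydroxyphenylacetic acid | OC(=O)Cc1ccc(O)cc1 | starting material
3 | 2-(4-hydroxyphenyl)-1-(2,4,6-trihydroxyphenyl)ethan-1-one | O=C(Cc1ccc(O)cc1)c1c(O)cc(O)cc1O | intermediate
4 | 1-[2,4-bis(TBS-oxy)-6-hydroxyphenyl]-2-[4-(TBS-oxy)phenyl]ethan-1-one | O=C(Cc1ccc(O[Si](C)(C)C(C)(C)C)cc1)c1c(O)cc(O[Si](C)(C)C(C)(C)C)cc1O[Si](C)(C)C(C)(C)C | intermediate
5 | 1-[2,4-bis(TBS-oxy)-6-hydroxyphenyl]-2-[4-(TBS-oxy)phenyl]ethane-1,2-dione | O=C(C(=O)c1c(O)cc(O[Si](C)(C)C(C)(C)C)cc1O[Si](C)(C)C(C)(C)C)c1ccc(O[Si](C)(C)C(C)(C)C)cc1 | intermediate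
6 | 1-[4,6-bis(TBS-oxy)-3-[(dimethylamino)methyl]-2-hydroxyphenyl]-2-[4-(TBS-oxy)phenyl]ethane-1,2-dione | O=C(C(=O)c1c(O)c(CN(C)C)c(O[Si](C)(C)C(C)(C)C)cc1O[Si](C)(C)C(C)(C)C)c1ccc(O[Si](C)(C)C(C)(C)C)cc1 | intermediate
7 | [4,6-bis(TBS-oxy)-2-hydroxy-3-[2-[4-(TBS-oxy)phenyl]-2-oxoacetyl]phenyl]methyl-trimethylammonium trifluoromethanesulfonate | O=C(C(=O)c1c(O)c(C[N+](C)(C)C)c(O[Si](C)(C)C(C)(C)C)cc1O[Si](C)(C)C(C)(C)C)c1ccc(O[Si](C)(C)C(C)(C)C)cc1.[O-]S(=O)(=O)C(F)(F)F | intermediate
8 | tert-butyldimethyl(4-vinylphenoxy)silane (4-(TBS-oxy)styrene) | C=Cc1ccc(O[Si](C)(C)C(C)(C)C)cc1 | starting material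
9 | copper-bound ortho-quinone methide, 3,5-bis(TBS-oxy)-6-methylidene-2-[2-[4-(TBS-oxy)phenyl]-2-oxoacetyl]cyclohexa-2,4-dien-1-one (not isolated; drawn without the metal) | C=C1C(=O)C(C(=O)C(=O)c2ccc(O[Si](C)(C)C(C)(C)C)cc2)=C(O[Si](C)(C)C(C)(C)C)C=C1O[Si](C)(C)C(C)(C)C | intermediate
10 | 1-[(2S)-5,7-bis(TBS-oxy)-2-[4-(TBS-oxy)phenyl]-3,4-dihydro-2H-chromen-8-yl]-2-[4-(TBS-oxy)phenyl]ethane-1,2-dione | O=C(C(=O)c1c(O[Si](C)(C)C(C)(C)C)cc(O[Si](C)(C)C(C)(C)C)c2c1O[C@H](c1ccc(O[Si](C)(C)C(C)(C)C)cc1)CC2)c1ccc(O[Si](C)(C)C(C)(C)C)cc1 | intermediate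
11 | 1-[(2S)-5,7-dihydroxy-2-(4-hydroxyphenyl)-3,4-dihydro-2H-chromen-8-yl]-2-(4-hydroxyphenyl)ethane-1,2-dione | O=C(C(=O)c1c(O)cc(O)c2c1O[C@H](c1ccc(O)cc1)CC2)c1ccc(O)cc1 | target

**Step count and risks**

Total steps: 7. Longest linear sequence: 7 steps (1 → 11); 8 is used as bought.

Steps most likely to fail:

1. Step 6 (Proposed new method). The catalyst may discriminate the two faces of the chelated quinone methide poorly, the amine released may slow the copper catalyst, or the electron-rich styrene may oligomerise cationically before it is captured. Fallback with known chemistry, setting out from 6 and coming back at 10: the Mannich base 6 is heated with 8 (4 equiv) in toluene at 120 °C in a sealed vessel. Thermal loss of dimethylamine gives the free form of 9, which adds the styrene without catalyst to give the racemic tetrasilyl flavan F1. Preparative HPLC on a chiral stationary phase (cellulose tris(3,5-dimethylphenylcarbamate)) then separates 10 from the (2R)-tetrasilyl flavan F2, which is set aside.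

2. Step 4. The chelated, acyl-deactivated phenol may react sluggishly with the iminium ion, attack may stray to the ring carbon between the two silyloxy groups, or a silyl group may be lost under the basic conditions. Fallback setting out from 5 and coming back at 6: 5 is heated with paraformaldehyde and PhB(OH)2 (cat. propionic acid, toluene, reflux, water removal). The new C–C bond then forms inside a boron-bound cyclic transition state and can only go ortho to the phenol, giving the 2-phenyl-4H-1,3,2-benzodioxaborin F3. Boron is removed by exchange with propane-1,3-diol to give the salicyl alcohol F4, which on warming with Me2NH (2 M in THF, 60 °C) passes through the quinone methide to 6.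

3. Step 3. Hot selenous acid may strip silyl ethers, the oxidation may stall on the hindered chelated ketone, or colloidal selenium may be hard to remove. Fallback setting out from 4 and coming back at 5: 4 is converted with KN(SiMe3)2 (2.2 equiv, THF, −78 °C) into the phenoxide–enolate, which is hydroxylated with 3-phenyl-2-(phenylsulfonyl)oxaziridine to give the α-hydroxy ketone F5 (racemic). Oxidation of this benzoin with 2-iodoxybenzoic acid (EtOAc, 70 °C) gives 5.

Further compounds
F1 | step 6 | racemic 1-[5,7-bis(TBS-oxy)-2-[4-(TBS-oxy)phenyl]-3,4-dihydro-2H-chromen-8-yl]-2-[4-(TBS-oxy)phenyl]ethane-1,2-dione | O=C(C(=O)c1c(O[Si](C)(C)C(C)(C)C)cc(O[Si](C)(C)C(C)(C)C)c2c1OC(c1ccc(O[Si](C)(C)C(C)(C)C)cc1)CC2)c1ccc(O[Si](C)(C)C(C)(C)C)cc1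
F2 | step 6 | 1-[(2R)-5,7-bis(TBS-oxy)-2-[4-(TBS-oxy)phenyl]-3,4-dihydro-2H-chromen-8-yl]-2-[4-(TBS-oxy)phenyl]ethane-1,2-dione | O=C(C(=O)c1c(O[Si](C)(C)C(C)(C)C)cc(O[Si](C)(C)C(C)(C)C)c2c1O[C@@H](c1ccc(O[Si](C)(C)C(C)(C)C)cc1)CC2)c1ccc(O[Si](C)(C)C(C)(C)C)cc1
F3 | step 4 | 1-[5,7-bis(TBS-oxy)-2-phenyl-4H-1,3,2-benzodioxaborin-8-yl]-2-[4-(TBS-oxy)phenyl]ethane-1,2-dione | O=C(C(=O)c1c2OB(c3ccccc3)OCc2c(O[Si](C)(C)C(C)(C)C)cc1O[Si](C)(C)C(C)(C)C)c1ccc(O[Si](C)(C)C(C)(C)C)cc1
F4 | step 4 | 1-[4,6-bis(TBS-oxy)-2-hydroxy-3-(hydroxymethyl)phenyl]-2-[4-(TBS-oxy)phenyl]ethane-1,2-dione | O=C(C(=O)c1c(O)c(CO)c(O[Si](C)(C)C(C)(C)C)cc1O[Si](C)(C)C(C)(C)C)c1ccc(O[Si](C)(C)C(C)(C)C)cc1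
F5 | step 3 | 1-[2,4-bis(TBS-oxy)-6-hydroxyphenyl]-2-hydroxy-2-[4-(TBS-oxy)phenyl]ethan-1-one (racemic) | O=C(C(O)c1ccc(O[Si](C)(C)C(C)(C)C)cc1)c1c(O)cc(O[Si](C)(C)C(C)(C)C)cc1O[Si](C)(C)C(C)(C)C
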